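**Assumptions**
- Coniferaldehyde, vanillin, the D-fructose-derived Shi ketone and the Noyori Ru–XylBINAP/DPEN precatalyst are taken as commercially available.
- Catalysts, bases, solvents and reagents that leave no non-hydrogen atom in a product are named in the conditions and not numbered.
- Lignan numbering is used to track atoms: ring O–C7(Ar)–C8(C9H2OH)–C8'(C7'H(OH)Ar')–C9'H2. The target is ring (2S,3R,4S) with an (S)-carbinol, i.e. all-trans on the ring.

**Retrosynthetic overview**
1. Target ⇐ removal of two aryl pivalates; C9 CH2OH ⇐ vinyl (ozonolysis/NaBH4); C7' carbinol ⇐ aryl ketone (catalyst-controlled hydrogenation).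
2. The tetrahydrofuran is made in one step by a new Pd-catalysed oxa-[3+2] annulation of a (2R,3R)-2-aryl-3-vinyloxirane with an aryl vinyl ketone. It forms O–C9' and C8–C8', relays C7 from the epoxide and sets C8 and C8'.
3. Epoxide ⇐ Shi epoxidation of the (E)-arylbutadiene from coniferaldehyde (sets C7); enone ⇐ vanillin + vinylMgBr, then oxidation.
4. Ring order: oxirane (temporary), then tetrahydrofuran. Both phenols are carried as pivalates so the benzylic epoxide is isolable and one final step unmasks both.

**Route**

Step 1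
Reactants: 1 coniferaldehyde, (E)-3-(4-hydroxy-3-methoxyphenyl)prop-2-enal; 2 pivaloyl chloride
Product: 3 (E)-2-methoxy-4-(3-oxoprop-1-en-1-yl)phenyl pivalate
Conditions: PivCl, Et3N, DMAP (cat.), CH2Cl2, 0 °C → rt
Reagents that add atoms: pivaloyl chloride (2), CC(C)(C)C(=O)Cl
Why: Phenol O-acylation (nucleophilic acyl substitution); the acyloxy group makes the arene less electron-rich so the later benzylic epoxide can be handled, and no stereocentre is involved.

Step 2
Reactants: 3; 4 methyltriphenylphosphonium bromide
Product: 5 (E)-4-(buta-1,3-dien-1-yl)-2-methoxyphenyl pivalate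
Conditions: Ph3PCH3Br, KOt-Bu (slight deficit), THF, 0 °C; then 3, −78 → 0 °C
Reagents that add atoms: methyltriphenylphosphonium bromide (4), C[P+](c1ccccc1)(c1ccccc1)c1ccccc1.[Br-] (delivers CH2)
Why: Wittig methylenation of the enal carbonyl; the existing E-alkene is untouched and the hindered aryl pivalate is not attacked at low temperature.

Step 3
Reactants: 5; 6 Oxone (KHSO5)
Product: 7 2-methoxy-4-[(2R,3R)-3-vinyloxiran-2-yl]phenyl pivalate (trans)
Conditions: D-fructose-derived Shi ketone (30 mol %), Oxone, K2CO3, Bu4NHSO4, MeCN–DMM / aq. Na2B4O7–Na2EDTA (pH ≈ 10.5), −10 → 0 °C; Et3N-deactivated silica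
Reagents that add atoms: Oxone, potassium peroxymonosulfate (6), [K+].[O-]S(=O)(=O)OO (delivers the epoxide O)
Why: Shi asymmetric epoxidation (chiral dioxirane, spiro transition state) should take the trans-disubstituted aryl-bearing alkene over the terminal vinyl; the D-fructose ketone gives the (R,R)-epoxide in the same sense as for trans-β-methylstyrene, which sets C7.

Step 4
Reactants: 8 vanillin; 2 pivaloyl chloride
Product: 9 4-formyl-2-methoxyphenyl pivalate
Conditions: PivCl, Et3N, DMAP (cat.), CH2Cl2, 0 °C → rt
Reagents that add atoms: pivaloyl chloride (2), CC(C)(C)C(=O)Cl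
Why: Phenol O-acylation, as in step 1.

Step 5
Reactants: 9; 10 vinylmagnesium bromide
Product: 11 (±)-4-(1-hydroxyprop-2-en-1-yl)-2-methoxyphenyl pivalate
Conditions: CH2=CHMgBr (1.05 equiv), THF, −78 °C
Reagents that add atoms: vinylmagnesium bromide (10), C=C[Mg]Br
Why: Grignard 1,2-addition is much faster at the aldehyde than at the hindered aryl pivalate at −78 °C; the racemic carbinol is oxidised in the next step.

Step 6
Reactants: 11
Product: 12 4-acryloyl-2-methoxyphenyl pivalate (aryl vinyl ketone)
Conditions: MnO2, CH2Cl2, rt; use at once (BHT)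
Reagents that add atoms: none
Why: Chemoselective MnO2 oxidation of an allylic/benzylic alcohol to the enone.

Step 7 (new transformation)
Reactants: 7 (2R,3R)-vinyl epoxide; 12 aryl vinyl ketone (1.5 equiv)
Product: 13 2-methoxy-4-[(2S,3S,4S)-4-(3-methoxy-4-pivaloyloxybenzoyl)-3-vinyltetrahydrofuran-2-yl]phenyl pivalate (2,3-trans, 3,4-trans)
Conditions: Pd2(dba)3·CHCl3 (2.5 mol %), dppe (6 mol %), THF, 0 → 25 °C, slow addition of 7; then DBU (0.2 equiv), 25 °C
Reagents that add atoms: none (7 and 12 combine with no atoms lost or gained)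
Why: Proposed new method: Pd(0)-catalysed oxa-[3+2] annulation of a 2-aryl-3-vinyloxirane with a singly activated aryl vinyl ketone. Pd(0) ionises the allylic C8–O bond with inversion to give a zwitterionic π-allyl-Pd/benzylic alkoxide, leaving the C7–O bond and the C7 configuration untouched. The alkoxide adds oxa-Michael to the unsubstituted β-carbon of 12 (O–C9' bond), and the tethered enolate closes the five-membered ring at the internal allyl terminus anti to Pd (C8–C8' bond). That is net retention at C8, so the trans-epoxide gives the 2,3-trans ring, and π–σ–π equilibration leads to the same less hindered closure. C8' is α to the ketone and DBU equilibrates it to the all-trans isomer. Any reversible 1,2-adduct (vinyl dioxolane) can be re-ionised by Pd. The closest known reaction types are Pd-catalysed [3+2] cycloadditions of vinyl oxiranes with doubly activated alkenes or heterocumulenes, and of vinyl aziridines with enones.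

Step 8
Reactants: 13
Product: 14 2-methoxy-4-[(2S,3S,4S)-4-[(S)-hydroxy(3-methoxy-4-pivaloyloxyphenyl)methyl]-3-vinyltetrahydrofuran-2-yl]phenyl pivalate
Conditions: RuH(η1-BH4)[(R)-xylbinap][(R,R)-dpen] (1 mol %), H2 (8 atm), i-PrOH/THF, 25 °C (base-free)
Reagents that add atoms: none (H2 only)
Why: Noyori asymmetric hydrogenation (bifunctional outer-sphere hydride transfer) reduces C=O and not the terminal alkene; the (R)/(R,R) catalyst gives the (S)-aryl carbinol, the sense that gives (S)-1-arylalkanols, which sets C7' under catalyst control, and the base-free precatalyst avoids epimerising C8' or cleaving the aryl esters.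

Step 9
Reactants: 14; 15 ozone
Product: 16 2-methoxy-4-[(2S,3R,4S)-3-(hydroxymethyl)-4-[(S)-hydroxy(3-methoxy-4-pivaloyloxyphenyl)methyl]tetrahydrofuran-2-yl]phenyl pivalate (the C3 descriptor changes S → R by CIP priority only)
Conditions: O3, CH2Cl2–MeOH, pyridine (cat.), −78 °C (Sudan Red end-point); then NaBH4, −78 → 0 °C
Reagents that add atoms: ozone (15), [O-][O+]=O (delivers the O of CH2OH; the terminal CH2 is excised)
Why: Ozonolysis with in situ borohydride reduction turns the vinyl group into the C9 CH2OH; the alkene reacts far faster than the acylated guaiacyl rings, and the transient aldehyde is reduced before it can epimerise at C8 (all-trans is the thermodynamic arrangement in any case).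

Step 10
Reactants: 16
Product: 17 target, 4-[(2S,3R,4S)-4-[(S)-hydroxy(4-hydroxy-3-methoxyphenyl)methyl]-3-(hydroxymethyl)tetrahydrofuran-2-yl]-2-methoxyphenol
Conditions: NaOMe, MeOH, 0 °C → rt; aq. NH4Cl quench (no strong acid)
Reagents that add atoms: none
Why: Base-mediated transesterification removes both aryl pivalates; acid is avoided so the p-hydroxybenzylic C–O bonds and all four stereocentres are untouched.

**Compound list**
1 | coniferaldehyde, (E)-3-(4-hydroxy-3-methoxyphenyl)prop-2-enal | COc1cc(/C=C/C=O)ccc1O | starting material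
2 | pivaloyl chloride | CC(C)(C)C(=O)Cl | starting material (reagent)
3 | (E)-2-methoxy-4-(3-oxoprop-1-en-1-yl)phenyl pivalate | COc1cc(/C=C/C=O)ccc1OC(=O)C(C)(C)C | intermediate
4 | methyltriphenylphosphonium bromide | C[P+](c1ccccc1)(c1ccccc1)c1ccccc1.[Br-] | starting material (reagent)
5 | (E)-4-(buta-1,3-dien-1-yl)-2-methoxyphenyl pivalate | COc1cc(/C=C/C=C)ccc1OC(=O)C(C)(C)C | intermediate
6 | Oxone (potassium peroxymonosulfate) | [K+].[O-]S(=O)(=O)OO | starting material (reagent)
7 | 2-methoxy-4-[(2R,3R)-3-vinyloxiran-2-yl]phenyl pivalate | C=C[C@H]1O[C@@H]1c1ccc(OC(=O)C(C)(C)C)c(OC)c1 | intermediate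
8 | vanillin | COc1cc(C=O)ccc1O | starting material
9 | 4-formyl-2-methoxyphenyl pivalate | COc1cc(C=O)ccc1OC(=O)C(C)(C)C | intermediate
10 | vinylmagnesium bromide | C=C[Mg]Br | starting material (reagent)
11 | (±)-4-(1-hydroxyprop-2-en-1-yl)-2-methoxyphenyl pivalate | COc1cc(C(O)C=C)ccc1OC(=O)C(C)(C)C | intermediate
12 | 4-acryloyl-2-methoxyphenyl pivalate | COc1cc(C(=O)C=C)ccc1OC(=O)C(C)(C)C | intermediate
13 | 2-methoxy-4-[(2S,3S,4S)-4-(3-methoxy-4-pivaloyloxybenzoyl)-3-vinyltetrahydrofuran-2-yl]phenyl pivalate | COc1cc(C(=O)[C@@H]2CO[C@H](c3ccc(OC(=O)C(C)(C)C)c(OC)c3)[C@H]2C=C)ccc1OC(=O)C(C)(C)C | intermediate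
14 | 2-methoxy-4-[(2S,3S,4S)-4-[(S)-hydroxy(3-methoxy-4-pivaloyloxyphenyl)methyl]-3-vinyltetrahydrofuran-2-yl]phenyl pivalate | COc1cc([C@@H](O)[C@@H]2CO[C@H](c3ccc(OC(=O)C(C)(C)C)c(OC)c3)[C@H]2C=C)ccc1OC(=O)C(C)(C)C | intermediate
15 | ozone | [O-][O+]=O | starting material (reagent)
16 | 2-methoxy-4-[(2S,3R,4S)-3-(hydroxymethyl)-4-[(S)-hydroxy(3-methoxy-4-pivaloyloxyphenyl)methyl]tetrahydrofuran-2-yl]phenyl pivalate | COc1cc([C@@H](O)[C@@H]2CO[C@H](c3ccc(OC(=O)C(C)(C)C)c(OC)c3)[C@H]2CO)ccc1OC(=O)C(C)(C)C | intermediate
17 | 4-[(2S,3R,4S)-4-[(S)-hydroxy(4-hydroxy-3-methoxyphenyl)methyl]-3-(hydroxymethyl)tetrahydrofuran-2-yl]-2-methoxyphenol | COc1cc([C@@H](O)[C@@H]2CO[C@H](c3ccc(O)c(OC)c3)[C@H]2CO)ccc1O | target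

**Totals**
Total steps: 10. Longest linear sequence: 7 (steps 1–3, 7–10; the other branch, steps 4–6 then 7–10, is also 7).

**Three steps most likely to fail**
1. Step 7 (the new Pd oxa-[3+2]). Risks are Pd-mediated isomerisation of the zwitterion to a dienol/ketone, enone oligomerisation, and poor 2,3-selectivity. Fallback with known chemistry, building the same all-trans core a different way:
   - Evans Bu2BOTf/Et3N syn-aldol–lactonisation of methyl 4-[(S)-4-benzyl-2-oxooxazolidin-3-yl]-4-oxobutanoate with O-benzylvanillin gives the trans-paraconate (C7/C8).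
   - LiOOH cleavage, BH3·SMe2 reduction of the acid and TBS protection give the protected hydroxymethyl lactone.
   - LiHMDS lactone-enolate aldol with O-benzylvanillin, anti to C8, installs C8'/C7'.
   - LiAlH4, then selective primary tosylation with in situ Williamson closure by the C7 hydroxyl (retention) forms the tetrahydrofuran.
   - TBAF and H2/Pd–C complete the synthesis.
2. Step 8 (C7' control). The catalyst may be mismatched with the substrate's Felkin/chelate bias, and the α-branched ketone may be slow. Fallback: substrate-controlled hydride reduction (Zn(BH4)2 or L-Selectride) to the 7'-epimer, then Mitsunobu inversion with 4-nitrobenzoic acid; the nitrobenzoate is cleaved in step 10.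
3. Step 3 (Shi epoxidation). Risks are regioselectivity between the two diene alkenes and the lability of the aryl vinyl epoxide. Fallback: Luche reduction of 3 to the cinnamyl alcohol, Sharpless epoxidation with D-(−)-diethyl tartrate to the (2R,3R)-epoxy alcohol, Parikh–Doering oxidation and Wittig methylenation to reach the same epoxide 7.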